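At early times G is taken by D, by X and by L at once, so keep books on G.

    L + G → L.G (k1 = 1.8 L mol⁻¹ s⁻¹)
    G + X → G.X (k2 = 2.6 L mol⁻¹ s⁻¹)
    L.G + G.X → E (k3 = 65 L mol⁻¹ s⁻¹)
    G + D → G.D (k4 = 9.8 L mol⁻¹ s⁻¹)

| setting | eta | beta | theta |
|---|---|---|---|
| L | 10 mM | 10 mM | 10 mM |
| X | 15.0 mM | 15.0 mM | 15.0 mM |
| G | 20.0 mM | 30.0 mM | 45.0 mM |
| D | 10.0 mM | 10.0 mM | 10.0 mM |
| time | 1.0 min | 1.0 min | 1.0 min |

- which of these there is most of at the end, counted by the L in it, eta (L / E / L.G)
- which of these there is most of at the end, counted by the L in it, beta (L / E / L.G)
- which of these there is most of at the end, counted by the L in it, theta (L / E / L.G)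
- how much there is at the end of the one of these that leads, in percent of the L charged: eta
- how much there is at the end of the one of these that leads, in percent of the L charged: beta
- how much there is at the end of the one of these that leads, in percent of the L charged: theta

Counted by the charges, G is the limiting reagent in eta and beta: D, X and L can each take one G, 35.0 mM in total, which is more than the 20.0 mM or 30.0 mM charged.

The first entry is D. At the start of eta, G's reaction with D runs 2.5 times as fast as its reaction with X, so you book the 10.0 mM of D first and reckon with the G it leaves free: 10.0 mM in eta, 20.0 mM in beta.

The second entry divides that free G between L and X in proportion to their rates at the charges. L gets 31.6%, and this figure, the rate of L with G over the rates of L with G and X with G together, is L's share.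

The third entry is the pairing. The step to E has the largest constant, 65 L mol⁻¹ s⁻¹, so you book each L.G as E at once, with one G.X as partner, and there are partners enough because X's part is larger than L's.

Now close the books, taking the G charged as spent by the end. The books for eta give 3.16 mM of E and 3.68 mM of unpaired G.X, which leaves L at 68.4%, so L leads on these books. Beta puts E at 63.2%, so E leads. In theta the entry comes to 11.1 mM, more than the 10 mM of L, and the G charged exceeds the need. By this count G falls short in theta nowhere, so I expect E to lead there, and these books give no figure for it.

The forecast reads L at 64% in eta, E at 58% in beta, below my figure, and E at 85% in theta, holding that “D takes up G fastest”.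

The flask gives L at 65.2% in eta, E at 58.5% in beta and E at 84.8% in theta, against my 68.4% and 63.2% for the first two. The L that eta lost comes to 34.8% of the free G booked for it, beside the share of 31.6% reckoned at the charges. For a neighbour of eta with X at 9.0 mM you reckon L's share at 43.5%, which books L at 56.5%. That neighbour ends with L at 58.1%, E at 38.6% and L.G at 3.32%.

The numbers of this flask were drawn at random within sensible limits; what happens was integrated by code.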